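**Retrosynthetic overview**
- The target acid comes from its ethyl ester by saponification in the last step.
- The furan is the only ring. Its oxygen O1 and both of its bonds (O1–C2 and O1–C5) are traced back to dioxygen added across C3 and C6 of ethyl (3E,5E)-docosa-3,5-dienoate. In the forward direction a six-membered 1,2-dioxine ring closes first by [4+2] addition and is then contracted in the same flask to the five-membered furan.
- The feature the plan rests on: O1 lies between C2 (bearing CH2CO2H) and C5 (bearing n-hexadecyl), and C3 and C4 carry only hydrogen. Such a 2,5-dialkylfuran is the anhydro form of a 3,6-dialkyl-3,6-dihydro-1,2-dioxine, that is, of a 1,3-diene plus O2.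
- The 3,5-dienoate comes from the conjugated (2E,4E)-dienoate by kinetic deconjugation and geometric equilibration, and that from octadecanal and triethyl 4-phosphonocrotonate by a vinylogous Horner–Wadsworth–Emmons reaction.

Key step: step 4

Assumption: the target has no stereocentre, so the only stereochemical variable is the diene geometry, which is needed for the cycloaddition and disappears in the furan; octadecanal is used as the freshly distilled monomer.

**Step 1**
Reactants: 1 octadecanal; 2 triethyl 4-phosphonocrotonate (ethyl (2E)-4-(diethoxyphosphoryl)but-2-enoate)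
Product: 4 ethyl (2E,4E)-docosa-2,4-dienoate, via lithiated phosphonate 3 (not isolated)
Conditions: LiN(SiMe3)2, THF, −78 °C; then 1, −78 °C → rt
Reagents that add atoms: none
Why: Vinylogous Horner–Wadsworth–Emmons olefination, in which anion 3 adds through its phosphorus-bearing carbon to the aldehyde and elimination of diethyl phosphate should give the new C4=C5 bond mainly E with the 2E bond of the reagent kept; geometric purity at C4=C5 is not critical because that bond becomes a single bond in step 2.

**Step 2**
Reactants: 4 ethyl (2E,4E)-docosa-2,4-dienoate
Product: 6 ethyl (3E)-docosa-3,5-dienoate (5Z/5E mixture), via lithium trienolate 5 (not isolated)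
Conditions: LiN(i-Pr)2, HMPA, THF, −78 °C; then inverse quench into AcOH/THF, −78 °C
Reagents that add atoms: none
Why: Kinetic deconjugation of a dienoate, in which the HMPA-complexed amide removes a C6 proton to give the extended trienolate 5 and fast, irreversible protonation at C2 (the site of highest charge density) should leave C3=C4 E and give C5=C6 as a mixture expected to be Z-rich, as is usual for deconjugation of E enoates.

**Step 3**
Reactants: 6 ethyl (3E)-docosa-3,5-dienoate (5Z/5E mixture)
Product: 7 ethyl (3E,5E)-docosa-3,5-dienoate
Conditions: I2 (5 mol %), hexane, visible light, rt; crystallisation from EtOH at −20 °C or AgNO3–SiO2 chromatography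
Reagents that add atoms: none
Why: Iodine-atom catalysed geometric equilibration of a conjugated diene, in which reversible addition of an iodine atom gives an allylic radical that rotates before losing iodine, so the mixture should drift to the thermodynamically preferred E,E isomer without moving the diene out of the 3,5-position because no acid or base is present; residual E,Z material stays in the mother liquor and can be resubmitted.

**Step 4**
Reactants: 7 ethyl (3E,5E)-docosa-3,5-dienoate; 8 dioxygen
Product: 12 ethyl 2-(5-hexadecylfuran-2-yl)acetate, via cis-dioxine 9 (not isolated), via hydroxy enone 10 (not isolated), via lactol 11 (not isolated)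
Conditions: O2, 5,10,15,20-tetraphenylporphyrin (1 mol %), CH2Cl2, white LED, −20 °C; Ar purge, dark; Et3N (0.3 equiv), 0 °C → rt; then TsOH·H2O (0.4 equiv), rt
Reagents that add atoms: none
Why: Energy transfer from the excited porphyrin gives singlet oxygen, which adds suprafacially in a [4+2] hetero-Diels–Alder manner to the s-cis conformer of the E,E diene across C3 and C6 and closes the six-membered 1,2-dioxine ring of 9; the closest known reaction type is the dye-sensitised photooxygenation of acyclic 1,3-dienes to 3,6-dihydro-1,2-dioxines followed by their base-induced conversion into furans. Once light and oxygen are removed, Et3N takes the ring proton at C3, the more acidic one because of the neighbouring CH2CO2Et group, and the O–O bond breaks in a Kornblum–DeLaMare rearrangement to the Z-configured 6-hydroxy-3-oxo enoate 10. The Z alkene inherited from the dioxine holds the C6 hydroxyl within reach of the C3 ketone, so the furan ring closes by 5-exo-trig hemiketalisation to lactol 11 and acid-catalysed loss of water aromatises it to 12; the ring oxygen is the atom delivered to C6 in the cycloaddition (O1–C5) and its second bond (O1–C2) forms in the hemiketalisation. No stereocentre survives: the cis relation in 9 follows from the suprafacial addition to the E,E diene, and the centres of 9, 10 and 11 are erased on aromatisation. The step needs the [4+2] addition to beat the ene reaction at the allylic C2 and C7 methylenes, which is secured by the E,E geometry (s-cis conformer reached without allylic strain), by both alkenes being only 1,2-disubstituted and therefore slow ene partners, and by the low temperature. The regiochemistry of the proton removal is not critical, since taking the C6 proton would lead to the same furan, and purging oxygen before the base is added keeps the electron-rich furan from being photooxygenated in its turn.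

**Step 5**
Reactants: 12 ethyl 2-(5-hexadecylfuran-2-yl)acetate
Product: 14 2-(5-hexadecylfuran-2-yl)acetic acid, via lithium carboxylate 13 (not isolated)
Conditions: LiOH·H2O, THF/H2O, 0 °C → rt; then 1 M HCl, 0 °C, to pH 3–4
Reagents that add atoms: lithium hydroxide, [Li+].[OH-]
Why: Saponification (acyl–oxygen cleavage by hydroxide) of an unhindered ethyl ester, which the furan and the activated CH2 should tolerate in the cold, with brief acidification only to pH 3–4 so that the carboxylate is protonated without acid-induced opening of the 2,5-dialkylfuran.

**Compound list**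
1 | octadecanal | CCCCCCCCCCCCCCCCCC=O | starting material
2 | triethyl 4-phosphonocrotonate (ethyl (2E)-4-(diethoxyphosphoryl)but-2-enoate) | CCOC(=O)/C=C/CP(=O)(OCC)OCC | starting material
3 | lithiated phosphonate (lithium salt of 2 deprotonated at the phosphorus-bearing carbon) | [Li+].CCOC(=O)/C=C/[CH-]P(=O)(OCC)OCC | intermediate
4 | ethyl (2E,4E)-docosa-2,4-dienoate | CCCCCCCCCCCCCCCCC/C=C/C=C/C(=O)OCC | intermediate
5 | lithium trienolate of 4 (lithium 1-ethoxydocosa-1,3,5-trien-1-olate, C3=C4 E, other geometries not defined) | [Li+].CCOC([O-])=C/C=C/C=CCCCCCCCCCCCCCCCC | intermediate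
6 | ethyl (3E)-docosa-3,5-dienoate, 5Z/5E mixture (5Z expected to predominate) | CCCCCCCCCCCCCCCCC=C/C=C/CC(=O)OCC | intermediate
7 | ethyl (3E,5E)-docosa-3,5-dienoate | CCCCCCCCCCCCCCCC/C=C/C=C/CC(=O)OCC | intermediate
8 | dioxygen | O=O | starting material
9 | ethyl 2-[(3S*,6R*)-6-hexadecyl-3,6-dihydro-1,2-dioxin-3-yl]acetate (cis, racemic, one enantiomer drawn) | CCOC(=O)C[C@H]1C=C[C@@H](CCCCCCCCCCCCCCCC)OO1 | intermediate
10 | ethyl (4Z,6R*)-6-hydroxy-3-oxodocos-4-enoate (racemic, one enantiomer drawn) | CCOC(=O)CC(=O)/C=C\[C@H](O)CCCCCCCCCCCCCCCC | intermediate
11 | ethyl 2-[(5R*)-5-hexadecyl-2-hydroxy-2,5-dihydrofuran-2-yl]acetate (racemic, both C2 epimers) | CCOC(=O)CC1(O)C=C[C@@H](CCCCCCCCCCCCCCCC)O1 | intermediate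
12 | ethyl 2-(5-hexadecylfuran-2-yl)acetate | CCCCCCCCCCCCCCCCc1ccc(CC(=O)OCC)o1 | intermediate
13 | lithium 2-(5-hexadecylfuran-2-yl)acetate | [Li+].CCCCCCCCCCCCCCCCc1ccc(CC(=O)[O-])o1 | intermediate
14 | 2-(5-hexadecylfuran-2-yl)acetic acid | CCCCCCCCCCCCCCCCc1ccc(CC(=O)O)o1 | target

**Step count**
Total steps: 5. Longest linear sequence: 5 steps (1 → 14).

**Steps most likely to fail**

Step 4. Ene hydroperoxidation at the allylic C2 and C7 methylenes may outrun the cycloaddition, or the peroxide may open by β-elimination toward the ester instead of rearranging. The oxygen bridge would then be installed without singlet oxygen, setting out from 7 and returning at 12. Monoepoxidation of 7 with mCPBA (NaHCO3, CH2Cl2, 0 °C) should give the two vinyl oxiranes ethyl (3E)-4-(trans-3-hexadecyloxiran-2-yl)but-3-enoate F1 and ethyl 2-[trans-3-[(1E)-octadec-1-en-1-yl]oxiran-2-yl]acetate F2. Both should ring-expand under Cu(CF3COCHCOCF3)2 catalysis in hot toluene to the same ethyl 2-(5-hexadecyl-2,5-dihydrofuran-2-yl)acetate F3. Dehydrogenation of F3 with DDQ in hot benzene gives 12.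

Step 2. The ester trienolate may suffer conjugate addition of the amide, Claisen self-condensation, or protonation that returns conjugated material. The deconjugation would then be run on the carboxylate, setting out from 4 and returning at 6. Saponification of 4 (LiOH, THF/H2O, then HCl) should give (2E,4E)-docosa-2,4-dienoic acid F4. LiN(i-Pr)2 (2.2 equiv, THF, −78 → 0 °C) converts it into dilithium docosa-1,3,5-triene-1,1-diolate F5, which has no electrophilic carbonyl left. Kinetic protonation of F5 at C2 with cold dilute HCl should give (3E)-docosa-3,5-dienoic acid F6 as a 5Z/5E mixture. Fischer esterification (EtOH, catalytic H2SO4, rt) returns 6.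

Step 3. The radical equilibration may stop at a mixture in which E,Z isomers accompany the E,E diene through crystallisation. The E,E isomer would then be taken out chemically, setting out from 6 after the iodine treatment and returning at 7. Liquid SO2 with a trace of hydroquinone in a sealed vessel adds cheletropically to the E,E diene much faster than to its isomers and should give ethyl 2-(cis-5-hexadecyl-1,1-dioxo-2,5-dihydrothiophen-2-yl)acetate F7, which is separated from unreacted diene by crystallisation. Heating F7 in toluene extrudes SO2 by the stereospecific disrotatory path and returns pure 7.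

**Further compounds**
F1 | step 4 | ethyl (3E)-4-(trans-3-hexadecyloxiran-2-yl)but-3-enoate (racemic, one enantiomer drawn) | CCOC(=O)C/C=C/[C@H]1O[C@@H]1CCCCCCCCCCCCCCCC
F2 | step 4 | ethyl 2-[trans-3-[(1E)-octadec-1-en-1-yl]oxiran-2-yl]acetate (racemic, one enantiomer drawn) | CCOC(=O)C[C@H]1O[C@@H]1/C=C/CCCCCCCCCCCCCCCC
F3 | step 4 | ethyl 2-(5-hexadecyl-2,5-dihydrofuran-2-yl)acetate (cis/trans mixture, racemic) | CCOC(=O)CC1C=CC(CCCCCCCCCCCCCCCC)O1
F4 | step 2 | (2E,4E)-docosa-2,4-dienoic acid | CCCCCCCCCCCCCCCCC/C=C/C=C/C(=O)O
F5 | step 2 | dilithium docosa-1,3,5-triene-1,1-diolate (C3=C4 E, C5=C6 not defined) | [Li+].[Li+].[O-]C([O-])=C/C=C/C=CCCCCCCCCCCCCCCCC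
F6 | step 2 | (3E)-docosa-3,5-dienoic acid (5Z/5E mixture) | CCCCCCCCCCCCCCCCC=C/C=C/CC(=O)O
F7 | step 3 | ethyl 2-(cis-5-hexadecyl-1,1-dioxo-2,5-dihydrothiophen-2-yl)acetate (racemic, one enantiomer drawn) | CCOC(=O)C[C@H]1C=C[C@@H](CCCCCCCCCCCCCCCC)S1(=O)=O
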